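**Retrosynthetic overview**
1. Target 13 comes from tri-MOM ether 12 by one global acetal cleavage.
2. Key step: I cut two bonds of ring A at once, the hindered biaryl bond C1'–C7 and the C2'–prenyl bond. This leads back to a 3,4-bis(MOMO)-6-prenylbenzyne, a chromen-7-yl-lithium and prenyl bromide in a one-pot aryne carbolithiation/allylation. It replaces the Pd cross-coupling of two finished arenes.
3. The aryne precursor 7 comes from 4-chlorocatechol by bromination, MOM protection and Br/Mg exchange–prenylation. Cl is the aryne leaving group and the MOM ether directs lithiation.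
4. The chromenyl bromide 11 comes from 5-bromoresorcinol and prenal by a formal [3+3] (oxa-6π).
5. Ring order: both benzene rings are purchased. The pyran ring is the only ring formed (step 4).

Assumption: the SMILES has no stereocentre and no stereogenic alkene. The biaryl axis carries ortho substituents on ring A only, so it rotates freely. The target is therefore achiral and no enantiocontrol is needed.

**Step 1**
Reactants: 1, 4-chlorocatechol; 2, bromine
Product: 3, 4-bromo-5-chlorobenzene-1,2-diol
Conditions: Br2 (1.0 equiv), AcOH, 0 °C → rt
Reagents that add atoms: bromine, BrBr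
Why: Electrophilic aromatic bromination goes to C5, the only free position para to a hydroxyl, in the same way that catechol gives its 4,5-dibromide.

**Step 2**
Reactants: 3; 4, chloromethyl methyl ether (MOMCl)
Product: 5, 1-bromo-2-chloro-4,5-bis(methoxymethoxy)benzene
Conditions: MOMCl (3 equiv), i-Pr2NEt, CH2Cl2, 0 °C → rt
Reagents that add atoms: MOMCl, COCCl
Why: Phenol O-alkylation (acetal protection) installs MOM, which survives RMgX and RLi, directs ortho-lithiation strongly in step 6, and is removed by mild acid.

**Step 3**
Reactants: 5; 6, prenyl bromide (1-bromo-3-methylbut-2-ene)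
Product: 7, 1-chloro-4,5-bis(methoxymethoxy)-2-(3-methylbut-2-en-1-yl)benzene
Conditions: i-PrMgCl·LiCl, THF, –15 → 0 °C; then CuI (10 mol %), 6, –20 °C → rt
Reagents that add atoms: prenyl bromide, CC(C)=CCBr
Why: Turbo-Grignard Br/Mg exchange is chemoselective (C–Cl is inert and the o-chloroaryl-magnesium does not eliminate at these temperatures), and Cu-catalysed SN2 allylic substitution then occurs at the unhindered CH2 terminus of prenyl bromide.

**Step 4**
Reactants: 8, 5-bromoresorcinol; 9, 3-methylbut-2-enal (prenal)
Product: 10, 7-bromo-2,2-dimethyl-2H-chromen-5-ol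
Conditions: 9 (1.1 equiv), ethylenediammonium diacetate (10 mol %), toluene, reflux
Reagents that add atoms: 3-methylbut-2-enal, CC(C)=CC=O
Why: Knoevenagel-type condensation at C2 of the resorcinol gives an o-quinone methide that closes by oxa-6π electrocyclisation (formal [3+3]), and 5-substituted resorcinols such as orcinol and olivetol give the 5-hydroxy-7-substituted chromene, while limiting the aldehyde suppresses bis-annulation.

**Step 5**
Reactants: 10; 4, MOMCl
Product: 11, 7-bromo-5-(methoxymethoxy)-2,2-dimethyl-2H-chromene
Conditions: MOMCl, i-Pr2NEt, CH2Cl2, 0 °C → rt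
Reagents that add atoms: MOMCl, COCCl
Why: Phenol O-alkylation removes the acidic proton before Li/Br exchange, and the chromene alkene is inert to these conditions.

**Step 6 (key step)**
Reactants: 7; 11; 6, prenyl bromide
Product: 12, 7-[3,4-bis(methoxymethoxy)-2,6-bis(3-methylbut-2-en-1-yl)phenyl]-5-(methoxymethoxy)-2,2-dimethyl-2H-chromene
Conditions: (a) 11 (2 equiv), t-BuLi (4 equiv), THF, –78 °C; (b) 7, s-BuLi (1.05 equiv), THF, –78 °C, then added dropwise to (a) at –30 °C, → 0 °C; (c) CuBr·SMe2 (20 mol %), 6 (4 equiv), –78 °C → rt
Reagents that add atoms: prenyl bromide, CC(C)=CCBr (the aryl unit comes from reactant 11)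
Why: Directed ortho-lithiation of 7 at the C–H flanked by Cl and OMOM and loss of LiCl give the 3-alkoxyaryne, the aryllithium from 11 attacks the aryne carbon meta to oxygen (inductive/distortion control typical of 3-alkoxyarynes, which outweighs the small CH2 neighbour), and the resulting MOM-chelated C2'-lithium is allylated SN2 under Cu catalysis (aryne carbolithiation–electrophile trapping, the same logic as one-pot aryne routes to hindered 2-functionalised biaryls); no stereocentre is created.

**Step 7**
Reactants: 12
Product: 13, clusiachromene D
Conditions: 2 M aq HCl/MeOH (1:5, degassed), 45 °C, Ar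
Reagents that add atoms: none
Why: Acid-catalysed acetal hydrolysis cleaves aryl MOM ethers under conditions routinely tolerated by prenylated phenols and 2,2-dimethylchromenes, and excluding air protects the free catechol.

**Compound list**
1 | 4-chlorocatechol | Oc1ccc(Cl)cc1O | starting material
2 | bromine | BrBr | starting material (reagent)
3 | 4-bromo-5-chlorobenzene-1,2-diol | Oc1cc(Cl)c(Br)cc1O | intermediate
4 | chloromethyl methyl ether | COCCl | starting material (reagent)
5 | 1-bromo-2-chloro-4,5-bis(methoxymethoxy)benzene | COCOc1cc(Cl)c(Br)cc1OCOC | intermediate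
6 | prenyl bromide | CC(C)=CCBr | starting material
7 | 1-chloro-4,5-bis(methoxymethoxy)-2-prenylbenzene | COCOc1cc(Cl)c(CC=C(C)C)cc1OCOC | intermediate
8 | 5-bromoresorcinol | Oc1cc(O)cc(Br)c1 | starting material
9 | 3-methylbut-2-enal | CC(C)=CC=O | starting material
10 | 7-bromo-2,2-dimethyl-2H-chromen-5-ol | CC1(C)C=Cc2c(O)cc(Br)cc2O1 | intermediate
11 | 7-bromo-5-(methoxymethoxy)-2,2-dimethyl-2H-chromene | COCOc1cc(Br)cc2OC(C)(C)C=Cc12 | intermediate
12 | tri-O-MOM clusiachromene D | COCOc1cc(CC=C(C)C)c(c(CC=C(C)C)c1OCOC)-c1cc(OCOC)c2C=CC(C)(C)Oc2c1 | intermediate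
13 | clusiachromene D (achiral, C27H32O4) | CC(C)=CCc1cc(O)c(O)c(CC=C(C)C)c1-c1cc(O)c2c(c1)OC(C)(C)C=C2 | target

**Total steps:** 7.
**Longest linear sequence:** 5 (steps 1 → 2 → 3 → 6 → 7).

**Three steps most likely to fail**
1. **Step 6.** Possible failures are aryne self-trapping by lithiated 7, eroded regioselectivity next to the prenyl group, and protonation before allylation.
   Fallback: build ring A de novo by Stork–Danheiser transposition.
   - Convert cyclohexane-1,3-dione into 3-methoxy-2,6-diprenylcyclohex-2-enone (C-prenylation, O-methylation, LDA/prenyl bromide).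
   - Add the aryllithium from 11 (CeCl3) and hydrolyse to 3-aryl-2,4-diprenylcyclohex-2-enone.
   - α'-Hydroxylate (LiHMDS, Davis oxaziridine) and oxidise (DMP). The ene-1,2-dione tautomerises directly to the catechol.
2. **Step 4.** The annulation may attack C4 instead of C2, or annulate twice.
   Fallback: form the pyran ring last. Use the symmetric 3,5-bis(MOMO)phenyllithium (from 8) in step 6, deprotect, and run the prenal/EDDA annulation on the free tetraol. There the bulky 2,6-diprenylaryl group blocks C4/C6 of the resorcinol and enforces the cannabichromene-type mode.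
3. **Step 7.** Acid may cyclise the C2'-prenyl group onto the C3'-OH to give a chroman, and the catechol may oxidise.
   Fallback: change the protecting-group strategy to SEM ethers throughout. These should still direct the lithiation, and they are removed with fluoride (TBAF/DMPU), which avoids acid.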